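**Plan**
- Cuts, in retrosynthetic order: (1) the a1–C(=O) bond of ring A (ring A = the acylated benzene ring: a1 acyl carbon, a2 OH, a3 CH3, a4 OCH3, a5 CH2 bridge, a6 OH); (2) ring A itself across a5–a6 and a3–a4; (3) the CH2–C(sp) bond of the resulting methoxyalkyne; (4) the C8–CH2 bond and the pyranone ring C of the chromanone (ring B = its benzene ring).
- Enabling feature: read from a6 to a1, ring A carries OH, CH2R, OCH3, CH3, OR, H. This is the pattern that a 3-alkoxy-2-methylcyclobutenone (a6, a1, a2, a3) and a 1-methoxyalkyne (a4, a5) write in a Danheiser benzannulation.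
- Forward order: rings B and C first (from 2-methylphloroglucinol), then the C8 side chain up to the methoxyalkyne; the four-membered ring is made separately; ring A is then built on the alkyne, acylated at a1 (its only C–H) and debenzylated.
- Stereochemistry: the single stereocentre is bought as (R)-2-methylbutanoic acid and passes only through base-free steps (acid chloride formation, low-temperature acylation, neutral hydrogenolysis).

Key step: step 11

Remark: (R)-2-methylbutanoic acid is taken as purchasable in enantiopure form, and ring C is assumed to close in step 1 mainly through the hydroxyl remote from the methyl group (6-methyl isomer).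

**Step 1**
Reactants: 1 2-methylphloroglucinol; 2 3-methylbut-2-enoic acid
Product: 4 5,7-dihydroxy-2,2,6-trimethylchroman-4-one, via aryl enone 3 (not isolated)
Conditions: MeSO3H, P2O5, 70 °C
Reagents that add atoms: none
Why: Friedel–Crafts acylation at one of the two equivalent C–H positions gives enone 3, and acid-mediated oxa-Michael addition closes ring C; closure should go mainly through the hydroxyl flanked by C–H, because the hydroxyl next to the methyl group is buttressed into the hydrogen bond to the ketone, and any 8-methyl isomer would be removed here by crystallisation.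

**Step 2**
Reactants: 4 5,7-dihydroxy-2,2,6-trimethylchroman-4-one
Product: 6 5,7-dihydroxy-2,2,6-trimethyl-4-oxochromane-8-carbaldehyde, via chloro(methoxy)methyl adduct 5 (not isolated)
Conditions: Cl2CHOMe, TiCl4, CH2Cl2, 0 °C; then aq. HCl
Reagents that add atoms: dichloromethyl methyl ether (COC(Cl)Cl); water (O)
Why: Rieche formylation ortho to the titanium-bound 7-hydroxyl, where C8 is the only free position of ring B and adduct 5 hydrolyses to the aldehyde on aqueous work-up.

**Step 3**
Reactants: 6 5,7-dihydroxy-2,2,6-trimethyl-4-oxochromane-8-carbaldehyde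
Product: 7 5,7-bis(benzyloxy)-2,2,6-trimethyl-4-oxochromane-8-carbaldehyde
Conditions: BnBr, K2CO3, DMF, 70 °C
Reagents that add atoms: benzyl bromide (BrCc1ccccc1)
Why: Williamson ether synthesis; both phenols are hydrogen-bonded to a carbonyl group and so need heat and excess reagent, and they must be capped because free phenols would intercept the ketenes of step 11.

**Step 4**
Reactants: 7 5,7-bis(benzyloxy)-2,2,6-trimethyl-4-oxochromane-8-carbaldehyde
Product: 8 5,7-bis(benzyloxy)-8-(hydroxymethyl)-2,2,6-trimethylchroman-4-one
Conditions: NaBH4 (0.5 equiv), THF/MeOH, −20 °C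
Reagents that add atoms: none
Why: Chemoselective NaBH4 reduction, since the aryl aldehyde should react far faster at −20 °C than the chromanone ketone, a hindered vinylogous ester carbonyl flanked by the 5-benzyloxy group.

**Step 5**
Reactants: 8 5,7-bis(benzyloxy)-8-(hydroxymethyl)-2,2,6-trimethylchroman-4-one
Product: 9 5,7-bis(benzyloxy)-8-(bromomethyl)-2,2,6-trimethylchroman-4-one
Conditions: CBr4, PPh3, CH2Cl2, 0 °C; used at once
Reagents that add atoms: carbon tetrabromide (BrC(Br)(Br)Br)
Why: Appel bromination under neutral conditions converts the electron-rich benzylic alcohol into the bromide without acid that could ionise it or cleave the benzyl ethers.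

**Step 6**
Reactants: 10 2-chloro-1,1-dimethoxyethane
Product: 12 tributyl(methoxyethynyl)stannane, via lithium methoxyacetylide 11 (not isolated)
Conditions: LiNEt2 (3 equiv), THF, 0 °C; then Bu3SnCl, −78 → 25 °C; distillation
Reagents that add atoms: tributyltin chloride (CCCC[Sn](Cl)(CCCC)CCCC)
Why: Threefold base-induced elimination and deprotonation of the chloroacetal (loss of methanol and HCl) is the classical entry to alkoxyacetylides, and C-stannylation gives an ynol ether reagent that can be distilled free of amine.

**Step 7**
Reactants: 9 5,7-bis(benzyloxy)-8-(bromomethyl)-2,2,6-trimethylchroman-4-one; 12 tributyl(methoxyethynyl)stannane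
Product: 13 5,7-bis(benzyloxy)-8-(3-methoxyprop-2-yn-1-yl)-2,2,6-trimethylchroman-4-one
Conditions: Pd(PPh3)4 (5 mol %), THF, 60 °C
Reagents that add atoms: none
Why: Stille coupling of a benzylic bromide with an alkynylstannane; oxidative addition of the benzylic C–Br bond to zerovalent palladium is easy, alkynyl groups transfer from tin in preference to butyl, and the neutral medium spares the ketone, the benzyl ethers and the acid-sensitive ynol ether.

**Step 8**
Reactants: 14 propanoyl chloride; 15 ethoxyethyne
Product: 17 3-ethoxy-4-methylcyclobut-2-en-1-one (racemic), via methylketene 16 (not isolated)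
Conditions: Et3N (slow addition), Et2O, 0 → 25 °C
Reagents that add atoms: none
Why: Ketene–ynol ether [2+2] cycloaddition, in which the nucleophilic terminal carbon of ethoxyethyne attacks the carbonyl carbon of methylketene 16 and the ring closes at the oxygen-bearing carbon (the stereocentre is lost in step 9).

**Step 9**
Reactants: 17 3-ethoxy-4-methylcyclobut-2-en-1-one
Product: 18 3-hydroxy-2-methylcyclobut-2-en-1-one (enol form of 2-methylcyclobutane-1,3-dione)
Conditions: 1 M HCl, THF, 25 °C
Reagents that add atoms: water (O)
Why: Acid hydrolysis of the vinylogous ester gives the 1,3-dione, which should rest as the enol with the tetrasubstituted double bond, so that the methyl group now sits on the carbon between the two oxygenated carbons.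

**Step 10**
Reactants: 18 3-hydroxy-2-methylcyclobut-2-en-1-one
Product: 19 3-(benzyloxy)-2-methylcyclobut-2-en-1-one
Conditions: BnOH, PPh3, DIAD, THF, 0 → 25 °C
Reagents that add atoms: benzyl alcohol (OCc1ccccc1)
Why: Mitsunobu alkylation of a vinylogous carboxylic acid takes place on oxygen and avoids the C-benzylation expected from benzyl bromide and base; either oxygen of the symmetrical anion gives the same product.

**Step 11**
Reactants: 13 5,7-bis(benzyloxy)-8-(3-methoxyprop-2-yn-1-yl)-2,2,6-trimethylchroman-4-one; 19 3-(benzyloxy)-2-methylcyclobut-2-en-1-one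
Product: 24 5,7-bis(benzyloxy)-8-[4-(benzyloxy)-2-hydroxy-6-methoxy-5-methylbenzyl]-2,2,6-trimethylchroman-4-one, via vinylketene 20 (not isolated), via vinylcyclobutenone 21 (not isolated), via dienylketene 22 (not isolated), via cyclohexadienone 23 (not isolated)
Conditions: 19 (1.5 equiv), PhMe, 145 °C, sealed tube
Reagents that add atoms: none
Why: Thermal 4π electrocyclic opening of 19 gives vinylketene 20, whose ketene C=C adds to the ynol ether of 13 in a [2+2] cycloaddition to give 21; a second 4π opening to dienylketene 22, 6π electrocyclisation to 23 and tautomerisation give phenol 24 (Danheiser benzannulation of a cyclobutenone with an alkoxyalkyne). Ring A is closed by the 6π electrocyclic ring closure (a1–a6) after the two new bonds a5–a6 and a3–a4 were made in the [2+2] step. No stereocentre is formed, since the quaternary carbon of 21 is lost on ring opening. The one selectivity needed is the orientation of the [2+2] step, and the polarisation of the ynol ether secures it: its nucleophilic carbon, which carries the chromanylmethyl group, attacks the ketene carbonyl carbon and the oxygen-bearing carbon bonds to the ketene α-carbon, placing OCH3 at a4 and the bridge at a5. The methyl ynol ether has no β-hydrogen for retro-ene loss, the chromanone phenols are benzylated so that nothing traps the ketenes, and the opening of 19 concerns the same kind of 3-alkoxycyclobutenone that every alkoxyalkyne benzannulation passes through as 21, so 145 °C should suffice.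

**Step 12**
Reactants: 25 (R)-2-methylbutanoic acid
Product: 26 (R)-2-methylbutanoyl chloride
Conditions: (COCl)2 (1.05 equiv), DMF (cat.), CH2Cl2, 0 → 25 °C; used as solution
Reagents that add atoms: oxalyl chloride (O=C(Cl)C(=O)Cl)
Why: Acid chloride formation by Vilsmeier-type activation proceeds without base, so no ketene can form and the configuration of the α-carbon is kept.

**Step 13**
Reactants: 24 5,7-bis(benzyloxy)-8-[4-(benzyloxy)-2-hydroxy-6-methoxy-5-methylbenzyl]-2,2,6-trimethylchroman-4-one; 26 (R)-2-methylbutanoyl chloride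
Product: 27 5,7-bis(benzyloxy)-8-{4-(benzyloxy)-2-hydroxy-6-methoxy-5-methyl-3-[(2R)-2-methylbutanoyl]benzyl}-2,2,6-trimethylchroman-4-one
Conditions: TiCl4 (3 equiv), CH2Cl2, −78 → −30 °C
Reagents that add atoms: none
Why: Friedel–Crafts acylation directed by the titanium phenoxide of the a6 hydroxyl; a1 is the only unsubstituted carbon of rings A and B and is activated by ortho OH, ortho OBn and para OCH3, so acylation should occur below the temperature at which TiCl4 cleaves aryl benzyl ethers, and the absence of base keeps the α-stereocentre from enolising.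

**Step 14**
Reactants: 27 5,7-bis(benzyloxy)-8-{4-(benzyloxy)-2-hydroxy-6-methoxy-5-methyl-3-[(2R)-2-methylbutanoyl]benzyl}-2,2,6-trimethylchroman-4-one
Product: 28 5,7-dihydroxy-8-{2,4-dihydroxy-6-methoxy-5-methyl-3-[(2R)-2-methylbutanoyl]benzyl}-2,2,6-trimethylchroman-4-one
Conditions: H2 (1 atm), 10 % Pd/C, EtOAc, 25 °C
Reagents that add atoms: none
Why: Hydrogenolysis of the three aryl benzyl ethers under neutral conditions should leave the diarylmethane bridge, both aryl ketones, the methyl ether and the α-stereocentre untouched.

**Compound list**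
1 | 2-methylphloroglucinol (2-methylbenzene-1,3,5-triol) | Cc1c(O)cc(O)cc1O | starting material
2 | 3-methylbut-2-enoic acid | CC(C)=CC(=O)O | starting material
3 | 3-methyl-1-(2,4,6-trihydroxy-3-methylphenyl)but-2-en-1-one | CC(C)=CC(=O)c1c(O)cc(O)c(C)c1O | intermediate
4 | 5,7-dihydroxy-2,2,6-trimethylchroman-4-one | Cc1c(O)cc2OC(C)(C)CC(=O)c2c1O | intermediate
5 | 8-[chloro(methoxy)methyl]-5,7-dihydroxy-2,2,6-trimethylchroman-4-one | Cc1c(O)c(C(Cl)OC)c2OC(C)(C)CC(=O)c2c1O | intermediate
6 | 5,7-dihydroxy-2,2,6-trimethyl-4-oxochromane-8-carbaldehyde | Cc1c(O)c(C=O)c2OC(C)(C)CC(=O)c2c1O | intermediate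
7 | 5,7-bis(benzyloxy)-2,2,6-trimethyl-4-oxochromane-8-carbaldehyde | Cc1c(OCc2ccccc2)c(C=O)c2OC(C)(C)CC(=O)c2c1OCc1ccccc1 | intermediate
8 | 5,7-bis(benzyloxy)-8-(hydroxymethyl)-2,2,6-trimethylchroman-4-one | Cc1c(OCc2ccccc2)c(CO)c2OC(C)(C)CC(=O)c2c1OCc1ccccc1 | intermediate
9 | 5,7-bis(benzyloxy)-8-(bromomethyl)-2,2,6-trimethylchroman-4-one | Cc1c(OCc2ccccc2)c(CBr)c2OC(C)(C)CC(=O)c2c1OCc1ccccc1 | intermediate
10 | 2-chloro-1,1-dimethoxyethane (chloroacetaldehyde dimethyl acetal) | COC(CCl)OC | starting material
11 | lithium methoxyacetylide | [Li]C#COC | intermediate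
12 | tributyl(methoxyethynyl)stannane | CCCC[Sn](CCCC)(CCCC)C#COC | intermediate
13 | 5,7-bis(benzyloxy)-8-(3-methoxyprop-2-yn-1-yl)-2,2,6-trimethylchroman-4-one | COC#CCc1c(OCc2ccccc2)c(C)c(OCc2ccccc2)c2c1OC(C)(C)CC2=O | intermediate
14 | propanoyl chloride | CCC(=O)Cl | starting material
15 | ethoxyethyne | CCOC#C | starting material
16 | methylketene (prop-1-en-1-one) | CC=C=O | intermediate
17 | 3-ethoxy-4-methylcyclobut-2-en-1-one (racemic) | CCOC1=CC(=O)C1C | intermediate
18 | 3-hydroxy-2-methylcyclobut-2-en-1-one (enol of 2-methylcyclobutane-1,3-dione) | CC1=C(O)CC1=O | intermediate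
19 | 3-(benzyloxy)-2-methylcyclobut-2-en-1-one | CC1=C(OCc2ccccc2)CC1=O | intermediate
20 | 3-(benzyloxy)-2-methylbuta-1,3-dien-1-one | C=C(OCc1ccccc1)C(C)=C=O | intermediate
21 | 4-[1-(benzyloxy)ethenyl]-2-{[5,7-bis(benzyloxy)-2,2,6-trimethyl-4-oxochroman-8-yl]methyl}-3-methoxy-4-methylcyclobut-2-en-1-one (racemic) | COC1=C(Cc2c(OCc3ccccc3)c(C)c(OCc3ccccc3)c3c2OC(C)(C)CC3=O)C(=O)C1(C)C(=C)OCc1ccccc1 | intermediate
22 | 5-(benzyloxy)-2-{[5,7-bis(benzyloxy)-2,2,6-trimethyl-4-oxochroman-8-yl]methyl}-3-methoxy-4-methylhexa-1,3,5-trien-1-one (ketene carbon and benzyloxyvinyl group cis on the central double bond) | O=C=C(Cc1c(OCc2ccccc2)c(C)c(OCc2ccccc2)c2c1OC(C)(C)CC2=O)/C(OC)=C(/C)C(=C)OCc1ccccc1 | intermediate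
23 | 5-(benzyloxy)-2-{[5,7-bis(benzyloxy)-2,2,6-trimethyl-4-oxochroman-8-yl]methyl}-3-methoxy-4-methylcyclohexa-2,4-dien-1-one | O=C1CC(OCc2ccccc2)=C(C)C(OC)=C1Cc1c(OCc2ccccc2)c(C)c(OCc2ccccc2)c2c1OC(C)(C)CC2=O | intermediate
24 | 5,7-bis(benzyloxy)-8-[4-(benzyloxy)-2-hydroxy-6-methoxy-5-methylbenzyl]-2,2,6-trimethylchroman-4-one | Oc1cc(OCc2ccccc2)c(C)c(OC)c1Cc1c(OCc2ccccc2)c(C)c(OCc2ccccc2)c2c1OC(C)(C)CC2=O | intermediate
25 | (R)-2-methylbutanoic acid | CC[C@@H](C)C(=O)O | starting material
26 | (R)-2-methylbutanoyl chloride | CC[C@@H](C)C(=O)Cl | intermediate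
27 | 5,7-bis(benzyloxy)-8-{4-(benzyloxy)-2-hydroxy-6-methoxy-5-methyl-3-[(2R)-2-methylbutanoyl]benzyl}-2,2,6-trimethylchroman-4-one | CC[C@@H](C)C(=O)c1c(O)c(Cc2c(OCc3ccccc3)c(C)c(OCc3ccccc3)c3c2OC(C)(C)CC3=O)c(OC)c(C)c1OCc1ccccc1 | intermediate
28 | 5,7-dihydroxy-8-{2,4-dihydroxy-6-methoxy-5-methyl-3-[(2R)-2-methylbutanoyl]benzyl}-2,2,6-trimethylchroman-4-one | CC[C@@H](C)C(=O)c1c(O)c(C)c(OC)c(Cc2c(O)c(C)c(O)c3c2OC(C)(C)CC3=O)c1O | target

**Step count and risks**
Total: 14 steps. Longest linear sequence: 9 steps (steps 1, 2, 3, 4, 5, 7, 11, 13, 14).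

Step 11 is the most likely to fail. Cyclobutenone 19 is a vinylogous ester and may open only at a temperature at which the ynol ether oligomerises or the vinylketene dimerises, and the phenol formed may be acylated by ketene still present. The fallback makes the same vinylketene 20 at room temperature by 1,4-dehydrochlorination instead of ring opening; it sets out from alkyne 13 and returns at phenol 24. Base-catalysed addition of benzyl alcohol (NaH cat., THF) to purchasable ethyl 2-methylbuta-2,3-dienoate should give ethyl 3-(benzyloxy)-2-methylbut-2-enoate F1. Saponification (LiOH, THF/H2O) gives 3-(benzyloxy)-2-methylbut-2-enoic acid F2, and oxalyl chloride gives 3-(benzyloxy)-2-methylbut-2-enoyl chloride F3. Slow addition of Et3N to F3 and 13 in toluene at 25 °C should generate 20, which is trapped by the ynol ether as 21. Warming to 80–110 °C then takes 21 through 22 and 23 to 24. Generation of vinylketenes from α,β-unsaturated acid chlorides and their [2+2] capture by electron-rich alkynes are known reactions.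

Step 7 is the second risk. Tin-to-palladium transfer at the doubly ortho-substituted benzylpalladium may be slow, so that homocoupling of the bromide, its ionisation and protodestannylation of the ynol ether take over. The fallback changes the nucleophile to an alkynylzinc, which transmetalates at or below room temperature; it sets out from bromide 9 and returns at alkyne 13. Stannane 12 is treated with MeLi (THF, −78 °C) to regenerate amine-free lithium methoxyacetylide 11, and ZnCl2 gives (methoxyethynyl)zinc chloride F4. A Negishi benzyl–alkynyl coupling of F4 with 9 [PdCl2(DPEphos), DPEphos = bis[2-(diphenylphosphino)phenyl] ether, THF, 0 → 25 °C] should then give 13.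

Step 13 is the third risk. TiCl4 may cleave the chelated 5-benzyl ether before acylation and pass the freed benzyl group to a1, the a6 hydroxyl may be acylated on oxygen, and the titanium-bound ketone may slowly enolise. The fallback removes the benzyl groups first and acylates the free phloroglucinol-type ring; it sets out from phenol 24 and returns at target 28. Hydrogenolysis of 24 (H2, Pd/C, EtOAc) gives 8-(2,4-dihydroxy-6-methoxy-5-methylbenzyl)-5,7-dihydroxy-2,2,6-trimethylchroman-4-one F5. Classical Friedel–Crafts acylation of F5 with 26 (AlCl3, PhNO2/CH2Cl2, 0 °C), in which any O-acyl material rearranges to carbon, should deliver 28 directly, a1 again being the only C–H on rings A and B.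

**Further compounds**
F1 | step 11 | ethyl 3-(benzyloxy)-2-methylbut-2-enoate (E/Z mixture, either geometry serves) | CCOC(=O)C(C)=C(C)OCc1ccccc1
F2 | step 11 | 3-(benzyloxy)-2-methylbut-2-enoic acid (E/Z mixture) | CC(OCc1ccccc1)=C(C)C(=O)O
F3 | step 11 | 3-(benzyloxy)-2-methylbut-2-enoyl chloride (E/Z mixture) | CC(OCc1ccccc1)=C(C)C(=O)Cl
F4 | step 7 | (methoxyethynyl)zinc chloride | COC#C[Zn]Cl
F5 | step 13 | 8-(2,4-dihydroxy-6-methoxy-5-methylbenzyl)-5,7-dihydroxy-2,2,6-trimethylchroman-4-one | Oc1cc(O)c(C)c(OC)c1Cc1c(O)c(C)c(O)c2c1OC(C)(C)CC2=O
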